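The numbers in the tables were generated by integration for an exercise, and the scatter is random.

I was to read alpha, gamma, delta and epsilon at 10 min, so I first asked of the earlier runs what had finished by such a time, and I laid their times out as a ladder.

| flask | substrate | coupling partner | remark | time |
|---|---|---|---|---|
| blue | 18 mM (in portions, 3) | 0.70 equiv | run made earlier; portions every 2.0 min |  |
| amber | 44 mM (in portions, 3) | 0.70 equiv | run made earlier; portions every 2.0 min |  |
| teal | 140 mM (in portions, 3) | 0.70 equiv | run made earlier; portions every 2.0 min |  |
| alpha | 15 mM (in portions, 3) | 0.700 equiv | the portions of substrate follow each other after 2.0 min, the first at the start | 10 min |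
| gamma | 30 mM (in portions, 3) | 0.700 equiv | the portions of substrate follow each other after 2.0 min, the first at the start | 10 min |
| delta | 60 mM (in portions, 3) | 0.700 equiv | the portions of substrate follow each other after 2.0 min, the first at the start | 10 min |
| epsilon | 120 mM (in portions, 3) | 0.700 equiv | the portions of substrate follow each other after 2.0 min, the first at the start | 10 min |

- blue (time / min: target / %): 2.00: 16.8; 4.00: 41.3; 6.00: 64.7; 8.00: 68.1; 10.0: 69.9
- amber (time / min: target / %): 0.833: 21.3; 1.50: 23.1; 3.00: 47.0; 5.00: 67.3; 10.0: 69.2
- teal (time / min: target / %): 0.833: 29.5; 1.50: 29.6; 3.00: 57.9; 5.00: 69.6; 10.0: 68.8

(readings scatter by 1 percentage point)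

- a step back or a flat step of under half a percent of the largest counts as no turn
- a reading or a percentage of target counts all its forms, free or not
- the concentration of target that is asked is that of its free form alone
- "hardly changes" means that all values lie within two and a half points (for a concentration: within two and a half percent of the largest)
- a step back or a flat step of under half a percent of the largest counts as no turn

* [target] (only what is free in solution) at the end for alpha, gamma, delta, epsilon, in this order
* how that number moves from the first to the last of them (falls, then rises / falls all the way / rises all the way / rises, then falls / hardly changes)

The lowest rung was the burst after a portion. Teal read 29.5% after 0.833 min and 29.6% after 1.50 min, against 33.3% of the charge in its first portion, so teal's readings had levelled sooner than the gap of 2.0 min. The next rung was that gap itself, and dilution stretched the burst towards it: blue read less than teal, with 16.8% at 2.00 min, about half of what its first portion held. The top rung was the wait after the last portion, which went in at 4.00 min and left 6.00 min before the reading, longer than a gap. Over that stretch blue went from 64.7% at 6.00 min to 69.9% at 10.0 min, while amber ended at 69.2% and teal at 68.8%, close to what 0.70 equiv of coupling partner allows at one target per partner.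

So I carried one quantity: 10.5 mM for alpha, 21.0 mM for gamma, 42.0 mM for delta and 84.0 mM for epsilon. Each is the equivalents of coupling partner times the substrate charge, the partner ceiling on target in all its forms, with coupling partner as the limiting reagent.

The readings count every form of target, so my own reckoning stopped at this upper bound for free target, whereas the forecast went on to 10.2 mM, 20.8 mM, 41.8 mM and 83.5 mM, rises all the way, with the words “I take free ≈ total”.

The flasks gave 10.4 mM, 13.0 mM, 13.0 mM and 13.0 mM, which counts as rises all the way.

    substrate + coupling partner → target, rate k1*[substrate]^2*[coupling partner]^0.5 (k = 792 M⁻¹·⁵ min⁻¹)
    coupling partner + target ⇌ idle adduct, settled at all times (K = 96.9 M⁻¹)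
    crystals ⇌ target, rate k3*(cs3 - [target]) while solid is left; crystals form when [target] > cs3 (solubility = 13.0 mM, k = 3.29 min⁻¹)

In epsilon, target stood at 70.0% of the charge at 10.0 min, with crystals of 59.2% counted in and idle adduct at 0%. The partner ceiling less free target left 71.0 mM in epsilon, where the crystals came to 71.0 mM. In gamma, with idle adduct also at 0%, the same subtraction left 8.00 mM, and its crystals stood at 26.7% of its charge, or 8.00 mM.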